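| setting | Saturday's | Wednesday's | Monday's | eta | epsilon | alpha |
|---|---|---|---|---|---|---|
| starting material | 0.10 M | 0.10 M | 0.050 M | 0.10 M | 0.10 M | 0.10 M |
| partner | 0.11 M | 0.11 M | 0.11 M | 0.110 M | 0.110 M | 0.110 M |
| second substrate | 0.010 M | 0.040 M | 0.020 M | 0.0200 M | 0.0200 M | 0.0200 M |
| temperature | 45 °C | 56 °C | 45 °C |  | 60 °C | 40 °C |
| remark | run made earlier | run made earlier | run made earlier | at 60 °C until 12 min, from then on at 40 °C |  |  |
| time |  |  |  | 40 min | 40 min | 40 min |

| run | time / min | target / % |
|---|---|---|
| Saturday's | 6.00 | 29.9 |
| Saturday's | 20.0 | 20.5 |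
| Saturday's | 30.0 | 14.7 |
| Saturday's | 50.0 | 7.7 |
| Saturday's | 80.0 | 2.6 |
| Saturday's | 120 | 0.7 |
| Wednesday's | 4.00 | 21.5 |
| Wednesday's | 6.00 | 17.7 |
| Wednesday's | 10.0 | 11.7 |
| Wednesday's | 20.0 | 4.3 |
| Wednesday's | 30.0 | 3.0 |
| Wednesday's | 50.0 | 0.5 |
| Monday's | 20.0 | 25.3 |
| Monday's | 40.0 | 14.3 |
| Monday's | 60.0 | 8.3 |
| Monday's | 80.0 | 5.1 |
| Monday's | 120 | 4.4 |

(each reading ± 1 percentage point)

- in percentages every species weighs as the starting material in it: one side product counts as two
- steps thought possible: starting material + partner <-> target; partner <-> dormant form; starting material + target -> side product; partner -> decomposed reagent; second substrate + partner <-> second product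

1. the flask that comes out highest in amount of target, in percent of the starting material charged, or "all alike" when all lie within 1.5 percentage points (eta / epsilon / alpha / all alike)
2. target at the end, in percent of the starting material charged, eta
3. target at the end, in percent of the starting material charged, epsilon
4. target at the end, in percent of the starting material charged, alpha

- At late times the target in Saturday's run falls by a nearly constant share per minute, like a first-order lag discharging. Time is therefore the first setting: by hand, each further minute takes off the same share, and the readings from 20.0 min to 80.0 min make it 0.0344 min⁻¹ at 45 °C, an apparent first-order rate constant.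
- Temperature is the second setting: by hand, heat shortens the time constant, and Wednesday's run from 4.00 min to 20.0 min gives 0.101 min⁻¹ at 56 °C. I take the logarithm of the constant as straight in temperature, so it is 0.149 min⁻¹ at 60 °C and 0.0211 min⁻¹ at 40 °C. I carry this late decay constant, the share of the target lost per minute once the fast start is over, which means a time constant of 47.4 min in the cold.
- Second substrate is the third setting: by hand, it competes for partner and lowers the starting height of the decay line. Run back to zero time, Saturday's line starts at 40.8 % and Wednesday's at 32.1 %, though temperature changed as well. The second substrate of the new flasks lies between those two charges, so I take the mean, 36.5 %, as my own estimate of the height.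
- The time of the change is the fourth setting: by hand, the exponent adds up stretch by stretch. The flasks share one charge, so the exponents rank them, and alpha's 0.845 is smaller than eta's 2.37, which is smaller than epsilon's 5.94. My figures are 15.7 % for alpha, 3.41 % for eta and 0.0961 % for epsilon.
- The forecast names alpha and gives eta 4 %, epsilon 0.4 % and alpha 18 %, reading the fall as “apparently tracking free partner as the partner decomposes”. Its alpha figure stands above mine, but the order is the same.
- The simulation puts alpha highest, as forecast, with alpha at 14.1 %, eta at 4.64 % and epsilon at 1.19 %.

    starting material + partner ⇌ target (K = 13.0 M⁻¹, k = 0.0170 M⁻¹ s⁻¹, Ea = 67.0 kJ mol⁻¹, ΔH = 0 kJ mol⁻¹)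
    partner ⇌ dormant form (K = 0.420, k = 6.50 × 10⁻⁵ s⁻¹, Ea = 98.0 kJ mol⁻¹, ΔH = 4.00 kJ mol⁻¹)
    starting material + target → side product (k = 0.00720 M⁻¹ s⁻¹, Ea = 51.0 kJ mol⁻¹)
    partner → decomposed reagent (k = 3.30 × 10⁻⁴ s⁻¹, Ea = 91.0 kJ mol⁻¹)
    second substrate + partner ⇌ second product (K = 210 M⁻¹, k = 0.0500 M⁻¹ s⁻¹, Ea = 58.0 kJ mol⁻¹, ΔH = 6.00 kJ mol⁻¹)
    (constants at 40 °C)

- In eta, the turning of partner into decomposed reagent has half of its turnover up to 40 min behind it by 3.51 min and the side-product step by 5.31 min, both inside the hot stretch, which ends at 12 min with target at 8.27 %. On the cold stretch eta's target falls to 4.64 %, and the carried constant applied to that state gives 4.58 %; in alpha, starting from 22.9 % at 20.0 min, the same constant gives 15.0 % against the simulated 14.1 %.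

The runs are calculated on assumed constants; the scatter is artificial.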